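**Plan**
- Retrosynthesis: each indole C2=C3 bond is traced back to a lactam (C2 as C=O). Both C3–C3a bonds are then cut (amide enolate carbon plus aryne carbon), then the two N–C(=O) bonds (glutaryl unit), and last the N–C(tertiary) bond, with the vinyl group coming from an alkyne.
- Enabling feature: in each indole C3 is the neighbour of C2. With C2 at the amide level, the chain C2–C3–CH2–C3'–C2' is a glutaric diamide whose two α-carbons (C3, C3') can each be joined to C3a of the N-aryl ring.
- Forward: 2-chloroaniline is N-tert-propargylated and semihydrogenated, and two molecules are joined through nitrogen by glutaryl chloride. One base-mediated operation closes both five-membered lactam rings onto the purchased benzene rings, and reduction/dehydration turns them into the two indole pyrrole rings.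
- Stereochemistry: the target has none. The two C3 centres of the bis-oxindole form without control and are erased in the last step.

Key step: step 4

Remark: polonidine A as drawn has no stereocentre and no stereogenic axis, so it is a single achiral compound and the route needs no asymmetric step.

**Route**

Step 1
Reactants: 1 2-chloroaniline; 2 3-chloro-3-methylbut-1-yne
Product: 3 2-chloro-N-(2-methylbut-3-yn-2-yl)aniline
Conditions: CuCl (10 mol%), Et3N, THF, 0 °C → rt
Reagents that add atoms: none
Why: Copper-catalysed propargylic amination of a tertiary propargylic chloride (through the copper acetylide/allenylidene) should put the fully substituted carbon on nitrogen, stop after one alkylation for steric reasons, and, kept at room temperature, avoid copper-mediated closure to the dihydroquinoline.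

Step 2
Reactants: 3 2-chloro-N-(2-methylbut-3-yn-2-yl)aniline
Product: 4 2-chloro-N-(2-methylbut-3-en-2-yl)aniline
Conditions: H2 (1 atm), Lindlar catalyst, quinoline, EtOAc, rt
Reagents that add atoms: none
Why: Lindlar semihydrogenation of the terminal alkyne should stop at the vinyl group, and the poisoned palladium is not expected to touch the aryl C–Cl bond.

Step 3
Reactants: 4 2-chloro-N-(2-methylbut-3-en-2-yl)aniline (2 equiv); 5 glutaryl chloride (pentanedioyl dichloride)
Product: 7 N,N'-bis(2-chlorophenyl)-N,N'-bis(2-methylbut-3-en-2-yl)pentanediamide, via bromomagnesium anilide 6 (not isolated)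
Conditions: EtMgBr (1 equiv per 4), THF, 0 °C → rt; then 5 (0.45 equiv), 0 °C → rt
Reagents that add atoms: none
Why: N-Acylation of a metal anilide by an acid chloride; deprotonation makes up for the low nucleophilicity of the hindered ortho-chloro N-tert-alkylaniline and keeps the medium free of HCl, which would ionise the tertiary allylic C–N bond (7 may show slowly interconverting N–aryl rotamers, which is of no consequence).

Step 4
Reactants: 7 N,N'-bis(2-chlorophenyl)-N,N'-bis(2-methylbut-3-en-2-yl)pentanediamide
Product: 10 3,3'-methylenebis[1-(2-methylbut-3-en-2-yl)indolin-2-one] (meso/racemic mixture), via bis-aryne dienolate 8 (not isolated), via dilithium bis-indol-2-olate 9 (not isolated)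
Conditions: LiTMP (6 equiv), THF (0.02 M), −78 → 0 °C; aq. NH4Cl
Reagents that add atoms: none
Why: LiTMP removes an α-hydrogen of each amide and then H-3 of each chloroarene ring, loss of LiCl gives the arynes of 8 (the two rings need not react at the same moment), each enolate carbon adds to the aryne carbon ortho to nitrogen, and proton transfer to the transient aryl carbanions leaves the bis-enolate 9, which NH4Cl converts to 10. The closest known reaction is the strong-base (Bunnett-type) aryne cyclisation of N-alkyl-2-haloanilide enolates to oxindoles, here run twice in one molecule. Each lactam ring (N1, C2, C3, C3a, C7a) closes by 5-exo-dig attack of the enolate carbon on the aryne, forming C3–C3a. The two C3 stereocentres arise without control as a meso/racemic mixture, which is acceptable because step 5 makes both carbons trigonal. The step needs C- over O-arylation (either would close a five-membered ring) and capture by the enolate rather than by the base: the soft aryne prefers the carbon terminus as in the parent oxindole synthesis, the N-tert-alkyl group sits on the oxygen side of the amide and so places the aryl ring next to the α-carbon, LiTMP is too hindered to add quickly, and C-1 of the ring bears no hydrogen so only the 2,3-aryne can form. The conditions are purely anionic, so the vinyl groups, which have no allylic hydrogen for an ene reaction and would trap an ortho aryl radical or arylpalladium by 5-exo closure, should be left alone.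

Step 5
Reactants: 10 3,3'-methylenebis[1-(2-methylbut-3-en-2-yl)indolin-2-one]
Product: 12 polonidine A, bis[1-(2-methylbut-3-en-2-yl)-1H-indol-3-yl]methane, via bis-hemiaminal 11 (not isolated)
Conditions: DIBAL-H (5 equiv), CH2Cl2, −78 → 0 °C; aq. Rochelle salt; then PPTS (cat.), CH2Cl2, rt
Reagents that add atoms: none
Why: Partial reduction of the N-alkyl lactams by DIBAL-H to the 2-hydroxyindolines, followed by dehydration driven by aromatisation, is the known oxindole-to-indole conversion; the isolated vinyl groups are not hydroaluminated at this temperature and the mild acid spares the tertiary allylic N–C bonds.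

**Compound list**
1 | 2-chloroaniline | Nc1ccccc1Cl | starting material
2 | 3-chloro-3-methylbut-1-yne | C#CC(C)(C)Cl | starting material
3 | 2-chloro-N-(2-methylbut-3-yn-2-yl)aniline | C#CC(C)(C)Nc1ccccc1Cl | intermediate
4 | 2-chloro-N-(2-methylbut-3-en-2-yl)aniline | C=CC(C)(C)Nc1ccccc1Cl | intermediate
5 | glutaryl chloride (pentanedioyl dichloride) | O=C(Cl)CCCC(=O)Cl | starting material
6 | bromomagnesium N-(2-chlorophenyl)-N-(2-methylbut-3-en-2-yl)amide (not isolated) | C=CC(C)(C)N([Mg]Br)c1ccccc1Cl | intermediate
7 | N,N'-bis(2-chlorophenyl)-N,N'-bis(2-methylbut-3-en-2-yl)pentanediamide | C=CC(C)(C)N(C(=O)CCCC(=O)N(c1ccccc1Cl)C(C)(C)C=C)c1ccccc1Cl | intermediate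
8 | dilithium 1,5-dienolate of the glutaric diamide in which each N-aryl ring is a 2,3-didehydrophenyl (aryne) group (not isolated) | [Li+].[Li+].C=CC(C)(C)N(C([O-])=CCC=C([O-])N(C1=CC=CC#C1)C(C)(C)C=C)C1=CC=CC#C1 | intermediate
9 | dilithium 3,3'-methylenebis[1-(2-methylbut-3-en-2-yl)-1H-indol-2-olate] (not isolated) | [Li+].[Li+].C=CC(C)(C)n1c([O-])c(Cc2c([O-])n(C(C)(C)C=C)c3ccccc23)c2ccccc21 | intermediate
10 | 3,3'-methylenebis[1-(2-methylbut-3-en-2-yl)indolin-2-one], meso/racemic mixture at C3 and C3' | C=CC(C)(C)N1C(=O)C(CC2C(=O)N(C(C)(C)C=C)c3ccccc23)c2ccccc21 | intermediate
11 | 3,3'-methylenebis[1-(2-methylbut-3-en-2-yl)indolin-2-ol], diastereomer mixture (not isolated) | C=CC(C)(C)N1C(O)C(CC2C(O)N(C(C)(C)C=C)c3ccccc23)c2ccccc21 | intermediate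
12 | polonidine A, bis[1-(2-methylbut-3-en-2-yl)-1H-indol-3-yl]methane (achiral) | C=CC(C)(C)n1cc(Cc2cn(C(C)(C)C=C)c3ccccc23)c2ccccc21 | target

**Count**
Total steps: 5. Longest linear sequence: 5 steps (1 → 3 → 4 → 7 → 10 → 12; 5 enters at step 3).

**Steps most likely to fail**

Step 4. The second ring closure may lag behind the first, or intermolecular capture of an aryne (by base or by another enolate) may overtake the intramolecular C-arylation when two reactive sites sit in one molecule. The fallback closes one ring per molecule and adds the methylene bridge afterwards. It sets out from 4: the magnesium anilide 6 is acetylated with acetyl chloride to N-(2-chlorophenyl)-N-(2-methylbut-3-en-2-yl)acetamide F1. The same LiTMP treatment, now the single aryne closure of a simple acetanilide enolate, should give 1-(2-methylbut-3-en-2-yl)indolin-2-one F2. Knoevenagel condensation of F2 with paraformaldehyde (0.5 equiv, piperidine cat., EtOH, warm) should form 3-methylidene-1-(2-methylbut-3-en-2-yl)indolin-2-one F3, which a second molecule of F2 captures in situ by Michael addition. The route is rejoined at 10.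

Step 3. Acylation may stop at the mono-amide because of the crowded nitrogen, or the amide oxygen of the mono-acylated acid chloride may close onto the remaining acyl chloride with loss of the tertiary allyl group. The fallback builds the five-carbon chain by C–C bond formation from two small acyl units. It sets out from 4: anilide 6 is acylated with acetyl chloride to N-(2-chlorophenyl)-N-(2-methylbut-3-en-2-yl)acetamide F1 and, separately, with acryloyl chloride to N-(2-chlorophenyl)-N-(2-methylbut-3-en-2-yl)prop-2-enamide F4. F1 is deprotonated with LDA in THF at −78 °C, where the chloroarene ring should not yet be attacked, and F4 is added slowly. Michael addition of the amide enolate to the acrylamide should then give the glutaric diamide, and the route is rejoined at 7.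

Step 5. Reduction may stall at an aluminium enolate, run past the hemiaminal to the indoline, or the dehydration may need acid that the tertiary allylic N–C bond does not tolerate. The fallback reduces fully and then dehydrogenates. It sets out from 10: alane (LiAlH4/AlCl3, THF, 0 °C), which leaves isolated alkenes alone, should give 3,3'-methylenebis[1-(2-methylbut-3-en-2-yl)indoline] F5. Activated MnO2 in CH2Cl2 at rt should then dehydrogenate both N-alkylindolines, and the route is rejoined at 12.

**Further compounds**
F1 | step 4 | N-(2-chlorophenyl)-N-(2-methylbut-3-en-2-yl)acetamide | C=CC(C)(C)N(C(C)=O)c1ccccc1Cl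
F2 | step 4 | 1-(2-methylbut-3-en-2-yl)indolin-2-one | C=CC(C)(C)N1C(=O)Cc2ccccc21
F3 | step 4 | 3-methylidene-1-(2-methylbut-3-en-2-yl)indolin-2-one | C=CC(C)(C)N1C(=O)C(=C)c2ccccc21
F4 | step 3 | N-(2-chlorophenyl)-N-(2-methylbut-3-en-2-yl)prop-2-enamide | C=CC(=O)N(c1ccccc1Cl)C(C)(C)C=C
F5 | step 5 | 3,3'-methylenebis[1-(2-methylbut-3-en-2-yl)indoline] | C=CC(C)(C)N1CC(CC2CN(C(C)(C)C=C)c3ccccc23)c2ccccc21
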